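You want to know which flask ends highest in J after 3.0 h, and the first thing to reckon is how L is shared between two outlets.

| flask | L | G | temperature | remark | time |
|---|---|---|---|---|---|
| spring | 0.063 M | 6.5 µM | 26 °C | run made earlier |  |
| noon | 0.063 M | 26 µM | 51 °C | run made earlier |  |
| delta | 0.063 M | 13 µM | 30 °C |  | 3.0 h |
| gamma | 0.063 M | 13 µM | 45 °C |  | 3.0 h |
| epsilon | 0.063 M | 13 µM | 15 °C |  | 3.0 h |
| alpha | 0.063 M | 13 µM | 60 °C |  | 3.0 h |
- spring (time / h: J / %, L / %): 0.417: 4.1, 79.0; 0.833: 7.3, 65.1; 1.33: 10.8, 53.9; 1.50: 10.7, 50.2; 2.00: 13.1, 42.3; 2.50: 14.6, 36.5
- noon (time / min: J / %, L / %): 4.00: 9.1, 70.7; 10.0: 11.5, 51.1; 20.0: 10.0, 36.5; 30.0: 7.3, 30.0; 40.0: 5.2, 24.9; 50.0: 4.1, 20.5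

(standard deviation of a reading: 0.5 percentage points)
- the flask that comes out highest in amount of J, in percent of the L charged, or "all alike" when all lie within 1.5 percentage points (delta / gamma / epsilon / alpha / all alike)
- J at the end, in percent of the L charged, delta
- J at the end, in percent of the L charged, gamma
- J at the end, in percent of the L charged, epsilon
- J at the end, in percent of the L charged, alpha


In the first interval of the spring run L falls by 21.0% of the charge while J reaches 4.1%, so the L that went elsewhere stands to J as 4.12 to one. I take the J road to run with [G][L] and the side road to run with [L] squared and need no G, so their ratio falls as L is used and as G is added. That gives one quantity to carry, the break-even enzyme: the level of G at which, with L at its charge, the two roads take L equally. Spring gives it as 29.9 µM. At any moment the ratio is this level over [G], times [L] over its charge, and J's share of the L used, the selectivity, is one part in one plus that ratio.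

Now take two ways to the J of the last spring reading. Following the drifting share down to 36.5% of L gives 16.0%, while the reading says 14.6%, lower by 1.4 percentage points against a scatter of 0.5 points. The reading is the one that cheats, because it counts only the J still standing, and the noon run shows J does not stay: it falls from 11.5% to 4.1%.

For delta, with twice the G of spring, J's starting share is 30.3% instead of 17.8%, and by the same L of 36.5% it has made about 25.4%. For alpha the nearest reading is the first of the noon run, which puts the break-even enzyme at 67.6 µM, so the starting ratio is 5.20. That ratio, read at noon's temperature, stands above delta's starting 2.30, so this reckoning puts delta ahead of alpha. Gamma and epsilon I have not reckoned: gamma at 45 °C lies not far under noon's 51 °C, where J fell, and epsilon at 15 °C lies below the temperature of both runs, so my choice of delta over these two is a judgement, and on it I commit to delta.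

The forecast reads “Delta is narrowly highest.” and gives 15% for delta, 2.5% for gamma, 13% for epsilon and 0.6% for alpha, so for delta it stands below my reckoning.

The simulation gives delta, with 28.6% in delta, 2.64% in gamma, 20.7% in epsilon and 0% in alpha.

    G → Q (k = 1.30 × 10⁻⁴ min⁻¹, Ea = 281 kJ mol⁻¹)
    L + G → J + G, rate k2*[L]*[G]/(1 + ([L]/Km2)) (0.107 M, k = 544 M⁻¹ min⁻¹, Ea = 52.0 kJ mol⁻¹)
    J → Z (k = 0.00293 min⁻¹, Ea = 87.0 kJ mol⁻¹)
    2 L → E (k = 0.0951 M⁻¹ min⁻¹, Ea = 69.0 kJ mol⁻¹)
    (constants at 30 °C)

In delta, with 15.0% of L left after 3.00 h, the break-even enzyme reckons 39.0% of the charge sent down the J road, and the flask then holds 28.6% of J and 10.7% of Z, together 39.3%. In alpha, where the noon reading gave a starting ratio of 5.20, L leaves at the start by the road into E 4.9 times as fast as by the road into J, and after 3.00 h E stands at 95.3% of the charge.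

Readings and results are simulated from invented constants; noise was put on by code.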